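**Plan**

1. Central ring numbering: C1 (2-arylethyl), C2 (benzyl), C3 (OH), C4 (benzyl), C5 (OMe), C6 (benzyl). The retrosynthesis cuts the three phenolic O–benzyl bonds, takes the C6 benzylic CH2 back to an aroyl C=O, then cuts ring bonds C1–C2 and C5–C6 while restoring a CH2–CH2 bridge between C2 and C5.
2. Enabling feature: in the hexasubstituted benzene ring, C2–C3(OH)–C4–C5(OMe) is a 1,3-dioxygenated four-carbon run that coincides with the diene of the silyl dienol ether of 2,6-dibenzyl-3-methoxycyclohex-2-enone; the vicinal pair C1/C6 is an alkyne carrying the arylethyl chain and an aroyl group.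
3. Forward, arm A (4 steps): cyclohexane-1,3-dione is reductively benzylated at C2, converted to the methyl enol ether, benzylated at C6 and silylated to diene 10. Arm B (2 steps): 3-methoxybenzyl bromide is homologated to a but-3-ynyl arene and aroylated to ynone 17.
4. Ring formation: only the central benzene ring is built (step 7, cycloaddition then ethylene loss); the four outer rings arrive intact. The ketone is then reduced to CH2 and the benzyl ethers are removed.
5. Stereochemistry: the target has none; the racemic centres of 8, 18 and 21 are all erased downstream.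

Key step: step 7

Remark: the target has no stereocentre and no configurationally stable axis, so it is achiral and "single enantiomer" reduces to the one constitution shown; racemic intermediates are written without stereodescriptors.

**Route**

Step 1
Reactants: 1 cyclohexane-1,3-dione; 2 4-(benzyloxy)benzaldehyde
Product: 4 2-[4-(benzyloxy)benzyl]cyclohexane-1,3-dione, via Knoevenagel adduct 3 (not isolated)
Conditions: L-proline (20 mol %), Hantzsch ester (1.05 equiv), CH2Cl2, rt; product extracted into aq. NaHCO3 and re-acidified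
Reagents that add atoms: none
Why: Proline-catalysed Knoevenagel condensation gives arylidene dione 3, which the Hantzsch ester reduces by conjugate hydride transfer as it forms (organocatalytic reductive alkylation of a 1,3-dione), so bis-adduct formation and O-alkylation are avoided.

Step 2
Reactants: 4 2-[4-(benzyloxy)benzyl]cyclohexane-1,3-dione
Product: 5 2-[4-(benzyloxy)benzyl]-3-methoxycyclohex-2-en-1-one
Conditions: HC(OMe)3, p-TsOH·H2O (cat.), MeOH, rt to 50 °C
Reagents that add atoms: methanol, CO; trimethyl orthoformate, COC(OC)OC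
Why: Acid-catalysed enol etherification of a cyclic 1,3-dione (vinylogous esterification) with orthoformate as water scavenger; the dione is symmetrical, so a single enol ether results, and the benzyl ether tolerates catalytic acid.

Step 3
Reactants: 5 2-[4-(benzyloxy)benzyl]-3-methoxycyclohex-2-en-1-one; 6 4-(benzyloxy)benzyl bromide
Product: 8 2,6-bis[4-(benzyloxy)benzyl]-3-methoxycyclohex-2-en-1-one (racemic), via lithium enolate 7 (not isolated)
Conditions: LDA (1.1 equiv), THF, −78 °C; then 6, −78 to 0 °C
Reagents that add atoms: none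
Why: Stork–Danheiser kinetic α′-deprotonation of the vinylogous ester gives the cross-conjugated enolate 7, which the reactive benzylic bromide C-alkylates at C6; the new stereocentre forms as a racemate and is erased in step 4.

Step 4
Reactants: 8 2,6-bis[4-(benzyloxy)benzyl]-3-methoxycyclohex-2-en-1-one
Product: 10 1,3-bis[4-(benzyloxy)benzyl]-4-methoxy-2-(trimethylsilyloxy)cyclohexa-1,3-diene, via lithium dienolate 9 (not isolated)
Conditions: LDA (1.2 equiv), THF, −78 °C; TMSCl (1.5 equiv, with a little Et3N), −78 °C to rt; concentrate, pentane, filter under argon, use crude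
Reagents that add atoms: chlorotrimethylsilane, C[Si](C)(C)Cl
Why: A second kinetic α′-deprotonation at C6 (the regiochemistry that permits 6,6-dialkylation in Stork–Danheiser chemistry) gives cross-conjugated dienolate 9, and O-silylation of this lithium enolate gives the 1-methoxy-3-silyloxycyclohexa-1,3-diene.

Step 5
Reactants: 11 3-methoxybenzyl bromide; 12 1-(trimethylsilyl)propyne
Product: 15 1-(but-3-yn-1-yl)-3-methoxybenzene, via lithiated silylpropyne 13 (not isolated), via silylated alkyne 14 (not isolated)
Conditions: n-BuLi, THF, −78 °C; 11, −78 °C to rt; then K2CO3, MeOH, rt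
Reagents that add atoms: none
Why: Propargylic lithiation of the silylpropyne and SN2 alkylation by the benzylic bromide (the silyl group steers the ambident anion to the acetylenic rather than the allenic product), followed in the same flask by methanolysis of the C(sp)–Si bond.

Step 6
Reactants: 15 1-(but-3-yn-1-yl)-3-methoxybenzene; 16 4-(benzyloxy)benzoyl chloride
Product: 17 1-[4-(benzyloxy)phenyl]-5-(3-methoxyphenyl)pent-2-yn-1-one
Conditions: PdCl2(PPh3)2 (2 mol %), CuI (4 mol %), Et3N (1.2 equiv), THF, rt
Reagents that add atoms: none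
Why: Acyl Sonogashira coupling (oxidative addition of the aroyl chloride, transmetallation from the copper acetylide, reductive elimination) gives the ynone directly at room temperature without a separate oxidation or exposure of the propargylic CH2 to strong base.

Step 7
Reactants: 10 1,3-bis[4-(benzyloxy)benzyl]-4-methoxy-2-(trimethylsilyloxy)cyclohexa-1,3-diene; 17 1-[4-(benzyloxy)phenyl]-5-(3-methoxyphenyl)pent-2-yn-1-one
Product: 20 {3,5-bis[4-(benzyloxy)benzyl]-4-hydroxy-2-methoxy-6-[2-(3-methoxyphenyl)ethyl]phenyl}[4-(benzyloxy)phenyl]methanone, via bicyclo[2.2.2]octadiene adduct 18 (not isolated), via aryl trimethylsilyl ether 19 (not isolated)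
Conditions: 10 (2 equiv), o-xylene (ca. 2 M), BHT (cat.), base-washed sealed tube, 150 °C; then 1 M HCl, THF, rt
Reagents that add atoms: none
Why: The ring-locked s-cis diene, raised in HOMO energy by its two oxygen donors, should add the electron-poor ynone in a polarised, asynchronous normal-demand [4+2] cycloaddition to give bicyclo[2.2.2]octadiene 18, which at the same temperature undergoes retro-[4+2] loss of its CH2–CH2 bridge as ethylene, driven by aromatisation, to give silyl ether 19, and dilute acid then frees the C3 phenol. The closest known reaction type is the Alder–Rickert reaction of alkoxy- and silyloxycyclohexa-1,3-dienes with acetylenic ketones and esters. The benzene ring is closed by intermolecular cycloaddition, with both σ-bonds (C1–C2 and C5–C6) made in the same event, so no chain cyclisation is involved. No stereocentre is set: the two bridgehead centres of racemic 18 become sp2 when ethylene leaves. The step needs the regiochemistry that puts the aroyl group next to OMe, and the substrate secures it because the donor effects of OSiMe3 and OMe converge on the silyl enol ether terminus (future C2), which therefore carries the largest HOMO coefficient and bonds to the ynone β-carbon (future C1), leaving the methoxy-bearing terminus (future C5) to bond to the aroyl-bearing α-carbon (future C6). Only the saturated two-carbon bridge can be expelled as an alkene, and excess diene, high concentration and acid-free glassware are used to offset the steric demand of the fully substituted partners and the lability of the silyl enol ether.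

Step 8
Reactants: 20 {3,5-bis[4-(benzyloxy)benzyl]-4-hydroxy-2-methoxy-6-[2-(3-methoxyphenyl)ethyl]phenyl}[4-(benzyloxy)phenyl]methanone
Product: 21 2,6-bis[4-(benzyloxy)benzyl]-4-{[4-(benzyloxy)phenyl](hydroxy)methyl}-3-methoxy-5-[2-(3-methoxyphenyl)ethyl]phenol (racemic)
Conditions: LiAlH4 (3 equiv), THF, 0 °C to rt; aq. NaOH work-up
Reagents that add atoms: none
Why: Hydride addition to the diaryl ketone, with LiAlH4 chosen because the carbonyl is flanked by two ortho substituents and deactivated by the para phenoxide; benzyl and methyl aryl ethers are inert, and the racemic carbinol centre is removed in step 9.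

Step 9
Reactants: 21 2,6-bis[4-(benzyloxy)benzyl]-4-{[4-(benzyloxy)phenyl](hydroxy)methyl}-3-methoxy-5-[2-(3-methoxyphenyl)ethyl]phenol
Product: 22 2,4,6-tris[4-(benzyloxy)benzyl]-3-methoxy-5-[2-(3-methoxyphenyl)ethyl]phenol
Conditions: Et3SiH (5 equiv), TFA (10 equiv), CH2Cl2, 0 °C, short reaction time
Reagents that add atoms: none
Why: Ionic hydrogenation: TFA ionises the doubly benzylic carbinol to a diarylmethyl cation stabilised by the para-OH, ortho-OMe and para-benzyloxy groups, and excess silane, a far stronger hydride donor than an anisole ring is a π-nucleophile, should reduce it before it can cyclise onto the methoxyphenethyl ring, while aryl benzyl ethers tolerate brief dilute TFA at 0 °C.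

Step 10
Reactants: 22 2,4,6-tris[4-(benzyloxy)benzyl]-3-methoxy-5-[2-(3-methoxyphenyl)ethyl]phenol
Product: 23 2,4,6-tris(4-hydroxybenzyl)-3-methoxy-5-[2-(3-methoxyphenyl)ethyl]phenol (CNP0285788.0)
Conditions: H2 (1 atm), 10% Pd/C, EtOAc–MeOH, rt
Reagents that add atoms: none
Why: Palladium-catalysed hydrogenolysis of the three aryl benzyl ethers; the two methyl ethers and the diarylmethane and bibenzyl C–C bonds are inert at 1 atm and room temperature.

**Compound list**

1 | cyclohexane-1,3-dione | O=C1CCCC(=O)C1 | starting material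
2 | 4-(benzyloxy)benzaldehyde | O=Cc1ccc(OCc2ccccc2)cc1 | starting material
3 | 2-[4-(benzyloxy)benzylidene]cyclohexane-1,3-dione | O=C1CCCC(=O)C1=Cc1ccc(OCc2ccccc2)cc1 | intermediate (not isolated)
4 | 2-[4-(benzyloxy)benzyl]cyclohexane-1,3-dione | O=C1CCCC(=O)C1Cc1ccc(OCc2ccccc2)cc1 | intermediate
5 | 2-[4-(benzyloxy)benzyl]-3-methoxycyclohex-2-en-1-one | COC1=C(Cc2ccc(OCc3ccccc3)cc2)C(=O)CCC1 | intermediate
6 | 4-(benzyloxy)benzyl bromide | BrCc1ccc(OCc2ccccc2)cc1 | starting material
7 | lithium 6-[4-(benzyloxy)benzyl]-5-methoxycyclohexa-1,5-dien-1-olate | [Li]OC1=CCCC(OC)=C1Cc1ccc(OCc2ccccc2)cc1 | intermediate (not isolated)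
8 | 2,6-bis[4-(benzyloxy)benzyl]-3-methoxycyclohex-2-en-1-one (racemic) | COC1=C(Cc2ccc(OCc3ccccc3)cc2)C(=O)C(Cc2ccc(OCc3ccccc3)cc2)CC1 | intermediate
9 | lithium 2,6-bis[4-(benzyloxy)benzyl]-5-methoxycyclohexa-1,5-dien-1-olate | [Li]OC1=C(Cc2ccc(OCc3ccccc3)cc2)CCC(OC)=C1Cc1ccc(OCc2ccccc2)cc1 | intermediate (not isolated)
10 | 1,3-bis[4-(benzyloxy)benzyl]-4-methoxy-2-(trimethylsilyloxy)cyclohexa-1,3-diene | COC1=C(Cc2ccc(OCc3ccccc3)cc2)C(O[Si](C)(C)C)=C(Cc2ccc(OCc3ccccc3)cc2)CC1 | intermediate
11 | 3-methoxybenzyl bromide | COc1cccc(CBr)c1 | starting material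
12 | 1-(trimethylsilyl)propyne | CC#C[Si](C)(C)C | starting material
13 | [3-(trimethylsilyl)prop-2-yn-1-yl]lithium | [Li]CC#C[Si](C)(C)C | intermediate (not isolated)
14 | [4-(3-methoxyphenyl)but-1-yn-1-yl]trimethylsilane | COc1cccc(CCC#C[Si](C)(C)C)c1 | intermediate (not isolated)
15 | 1-(but-3-yn-1-yl)-3-methoxybenzene | COc1cccc(CCC#C)c1 | intermediate
16 | 4-(benzyloxy)benzoyl chloride | O=C(Cl)c1ccc(OCc2ccccc2)cc1 | starting material
17 | 1-[4-(benzyloxy)phenyl]-5-(3-methoxyphenyl)pent-2-yn-1-one | O=C(C#CCCc1cccc(OC)c1)c1ccc(OCc2ccccc2)cc1 | intermediate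
18 | {4,6-bis[4-(benzyloxy)benzyl]-1-methoxy-3-[2-(3-methoxyphenyl)ethyl]-5-(trimethylsilyloxy)bicyclo[2.2.2]octa-2,5-dien-2-yl}[4-(benzyloxy)phenyl]methanone (racemic) | COC12CCC(Cc3ccc(OCc4ccccc4)cc3)(C(O[Si](C)(C)C)=C1Cc5ccc(OCc6ccccc6)cc5)C(CCc7cccc(OC)c7)=C2C(=O)c8ccc(OCc9ccccc9)cc8 | intermediate (not isolated)
19 | {3,5-bis[4-(benzyloxy)benzyl]-2-methoxy-6-[2-(3-methoxyphenyl)ethyl]-4-(trimethylsilyloxy)phenyl}[4-(benzyloxy)phenyl]methanone | COc1cccc(CCc2c(Cc3ccc(OCc4ccccc4)cc3)c(O[Si](C)(C)C)c(Cc3ccc(OCc4ccccc4)cc3)c(OC)c2C(=O)c2ccc(OCc3ccccc3)cc2)c1 | intermediate (not isolated)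
20 | {3,5-bis[4-(benzyloxy)benzyl]-4-hydroxy-2-methoxy-6-[2-(3-methoxyphenyl)ethyl]phenyl}[4-(benzyloxy)phenyl]methanone | COc1cccc(CCc2c(Cc3ccc(OCc4ccccc4)cc3)c(O)c(Cc3ccc(OCc4ccccc4)cc3)c(OC)c2C(=O)c2ccc(OCc3ccccc3)cc2)c1 | intermediate
21 | 2,6-bis[4-(benzyloxy)benzyl]-4-{[4-(benzyloxy)phenyl](hydroxy)methyl}-3-methoxy-5-[2-(3-methoxyphenyl)ethyl]phenol (racemic) | COc1cccc(CCc2c(Cc3ccc(OCc4ccccc4)cc3)c(O)c(Cc3ccc(OCc4ccccc4)cc3)c(OC)c2C(O)c2ccc(OCc3ccccc3)cc2)c1 | intermediate
22 | 2,4,6-tris[4-(benzyloxy)benzyl]-3-methoxy-5-[2-(3-methoxyphenyl)ethyl]phenol | COc1cccc(CCc2c(Cc3ccc(OCc4ccccc4)cc3)c(O)c(Cc3ccc(OCc4ccccc4)cc3)c(OC)c2Cc2ccc(OCc3ccccc3)cc2)c1 | intermediate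
23 | 2,4,6-tris(4-hydroxybenzyl)-3-methoxy-5-[2-(3-methoxyphenyl)ethyl]phenol | COc1cccc(CCc2c(Cc3ccc(O)cc3)c(O)c(Cc3ccc(O)cc3)c(OC)c2Cc2ccc(O)cc2)c1 | target

**Step count**

Total: 10 steps. Longest linear sequence: 8 steps (1, 2, 3, 4, 7, 8, 9, 10); the ynone arm (steps 5, 6) is 2 steps.

**Steps most likely to fail**

Step 7 (key step). The cycloaddition between a fully substituted diene and an internal, β-alkyl ynone may be too slow. Thermal or hydrolytic loss of the silyl enol ether, or Mukaiyama–Michael addition with silyl transfer and no ring closure, could then overtake it. The fallback keeps the same two ring bonds but uses a smaller, more electrophilic activating group. It sets out from alkyne 15 and diene 10 and returns at carbinol 21. Alkyne 15 is deprotonated (n-BuLi, THF, −78 °C) to its lithium acetylide F1 and formylated with DMF (inverse quench into aqueous KH2PO4) to give 5-(3-methoxyphenyl)pent-2-ynal F2. Heated with 10 at lower temperature (toluene, 80–110 °C), F2 should give the bicyclo[2.2.2]octadiene carbaldehyde F3, which loses ethylene to the silylated benzaldehyde F4; dilute acid gives 3,5-bis[4-(benzyloxy)benzyl]-4-hydroxy-2-methoxy-6-[2-(3-methoxyphenyl)ethyl]benzaldehyde F5. Addition of commercial 4-(benzyloxy)phenylmagnesium bromide (3 equiv, THF, 0 °C to rt; the first equivalent deprotonates the phenol) to F5 gives 21. The route resumes at step 9; steps 6 and 8 fall away.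

Step 9. The diarylmethyl cation may be captured intramolecularly by the methoxyphenethyl ring (Friedel–Crafts closure of a seven-membered ring). Acidolytic loss of benzyl ethers with C-benzylation of the electron-rich rings is a second risk. The fallback avoids a free cation in acidic solution. It sets out from 21 and arrives directly at target 23: hydrogenation over Pd(OH)2/C in EtOAc–AcOH under 3–4 atm H2 cleaves the benzhydrylic C–O bond and the three O-benzyl groups in one operation. Steps 9 and 10 merge, and no new compound is formed.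

Step 4. Enolisation of 8 may occur at C4 (γ) rather than at the now tertiary C6, giving an isomeric diene, or the tetrasubstituted silyl enol ether may hydrolyse on handling. The fallback generates the same enolate regiospecifically by conjugate reduction. It sets out from 5 (with aldehyde 2) and returns at 10, replacing steps 3 and 4. Enolate 7 (LDA, THF, −78 °C) is added to 2 to give the aldol 2-[4-(benzyloxy)benzyl]-6-{[4-(benzyloxy)phenyl](hydroxy)methyl}-3-methoxycyclohex-2-en-1-one F6. Mesylation (MsCl, Et3N, CH2Cl2, 0 °C) gives the methanesulfonate F7, which DBU eliminates in the same flask to (6E)-2-[4-(benzyloxy)benzyl]-6-[4-(benzyloxy)benzylidene]-3-methoxycyclohex-2-en-1-one F8. L-Selectride (THF, −78 °C) should deliver hydride to the exocyclic benzylidene carbon, which can only produce lithium dienolate 9; TMSCl then gives 10.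

**Further compounds**

F1 | step 7 | lithium 4-(3-methoxyphenyl)but-1-yn-1-ide | [Li]C#CCCc1cccc(OC)c1
F2 | step 7 | 5-(3-methoxyphenyl)pent-2-ynal | O=CC#CCCc1cccc(OC)c1
F3 | step 7 | 4,6-bis[4-(benzyloxy)benzyl]-1-methoxy-3-[2-(3-methoxyphenyl)ethyl]-5-(trimethylsilyloxy)bicyclo[2.2.2]octa-2,5-diene-2-carbaldehyde (racemic) | COC12CCC(Cc3ccc(OCc4ccccc4)cc3)(C(O[Si](C)(C)C)=C1Cc5ccc(OCc6ccccc6)cc5)C(CCc7cccc(OC)c7)=C2C=O
F4 | step 7 | 3,5-bis[4-(benzyloxy)benzyl]-2-methoxy-6-[2-(3-methoxyphenyl)ethyl]-4-(trimethylsilyloxy)benzaldehyde | COc1cccc(CCc2c(Cc3ccc(OCc4ccccc4)cc3)c(O[Si](C)(C)C)c(Cc3ccc(OCc4ccccc4)cc3)c(OC)c2C=O)c1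
F5 | step 7 | 3,5-bis[4-(benzyloxy)benzyl]-4-hydroxy-2-methoxy-6-[2-(3-methoxyphenyl)ethyl]benzaldehyde | COc1cccc(CCc2c(Cc3ccc(OCc4ccccc4)cc3)c(O)c(Cc3ccc(OCc4ccccc4)cc3)c(OC)c2C=O)c1
F0 | step 9 | none | none
F6 | step 4 | 2-[4-(benzyloxy)benzyl]-6-{[4-(benzyloxy)phenyl](hydroxy)methyl}-3-methoxycyclohex-2-en-1-one (racemic, diastereomer mixture) | COC1=C(Cc2ccc(OCc3ccccc3)cc2)C(=O)C(C(O)c2ccc(OCc3ccccc3)cc2)CC1
F7 | step 4 | [4-(benzyloxy)phenyl]{3-[4-(benzyloxy)benzyl]-4-methoxy-2-oxocyclohex-3-en-1-yl}methyl methanesulfonate | COC1=C(Cc2ccc(OCc3ccccc3)cc2)C(=O)C(C(OS(C)(=O)=O)c2ccc(OCc3ccccc3)cc2)CC1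
F8 | step 4 | (6E)-2-[4-(benzyloxy)benzyl]-6-[4-(benzyloxy)benzylidene]-3-methoxycyclohex-2-en-1-one | COC1=C(Cc2ccc(OCc3ccccc3)cc2)C(=O)/C(=C/c2ccc(OCc3ccccc3)cc2)CC1
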